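**Retrosynthetic overview**

1. The O1/C2–C6 ring of the target is the 2,3-dihydro form of an aromatic γ-pyrone, and its only stereocentre, C2, is the ring carbon that carries the only large substituent (chain C1′–C23′). The route therefore cuts the exocyclic C2–C1′ bond.
2. Target ⇒ 2-methyl-4H-pyran-4-one (flat, achiral, complete ring with its C6-methyl) + (Z)-tricos-14-enyl Grignard reagent. A catalytic enantioselective dearomative α-alkylation through the 4-silyloxypyrylium ion joins chain and ring and sets C2 in the same bond formation.
3. C23 Grignard ⇒ (Z)-1-bromotricos-14-ene ⇒ C5′–C6′ sp3–sp3 copper-catalysed coupling of oleylmagnesium bromide (which brings the C14′=C15′ Z-alkene ready-made) with 1,5-dibromopentane.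
4. No ring is formed in the route: the single ring is bought as the γ-pyrone and is dearomatised in the last step.

Key step: step 3

Assumption: 2-methyl-4H-pyran-4-one (6) and isomerically pure (Z)-1-bromooctadec-9-ene (1) are taken as catalogue compounds; ring atoms are numbered as in the target (O1, C2 stereocentre, C3, C4 carbonyl, C5, C6 bearing CH3), chain atoms C1′–C23′.

**Route**

Step 1
Reactants: 1 (Z)-1-bromooctadec-9-ene (oleyl bromide); 2 1,5-dibromopentane
Product: 4 (Z)-1-bromotricos-14-ene, via oleylmagnesium bromide 3 (not isolated)
Conditions: Mg, THF, 40 °C; then added to 2 (4 equiv), Li2CuCl4 (3 mol %), THF, −10 °C → rt; excess 2 removed by vacuum distillation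
Reagents that add atoms: none
Why: Copper-catalysed sp3–sp3 cross-coupling of a primary alkyl Grignard reagent with a primary alkyl bromide forms C5′–C6′; the excess of the symmetrical dibromide should hold the reaction at mono-substitution, and the remote (Z)-alkene of the oleyl unit is a spectator, so its geometry is carried over unchanged.

Step 2
Reactants: 4 (Z)-1-bromotricos-14-ene
Product: 5 (Z)-tricos-14-enylmagnesium bromide (obtained and used as a titrated Et2O solution)
Conditions: Mg turnings (I2-activated), Et2O, slow addition, gentle reflux; titration
Reagents that add atoms: magnesium, [Mg]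
Why: Grignard formation by direct magnesium insertion into a primary alkyl bromide; the alkene lies thirteen carbons from the C–Mg bond (no cyclisation path), and slow addition at moderate dilution should limit Wurtz coupling.

Step 3
Reactants: 5 (Z)-tricos-14-enylmagnesium bromide; 6 2-methyl-4H-pyran-4-one
Product: 9 (2R)-6-methyl-2-[(14Z)-tricos-14-en-1-yl]-2,3-dihydro-4H-pyran-4-one, via silyloxypyrylium triflate 7 (not isolated), via silyl dienol ether 8 (not isolated)
Conditions: 6, TMSOTf (1.1 equiv), CH2Cl2, −78 °C; CuBr·SMe2 (5 mol %), Ph-BPE (6 mol %); 5 (1.3 equiv in Et2O) added over 2 h at −78 °C; then 1.25 M HCl in MeOH, −78 → 0 °C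
Reagents that add atoms: none
Why: Proposed new method: O-silylation of 6 by TMSOTf should give the 4-silyloxypyrylium salt 7, whose unsubstituted α-carbon (C6 of 6, C2 of the target) is attacked by the chiral alkylcopper(I) species formed from 5 and the CuBr/diphosphine complex to give the neutral silyl dienol ether 8, which cold acidic methanolysis protonates at C3 to unveil the dihydropyranone; the closest known reaction types are the Cu/diphosphine-catalysed enantioselective additions of Grignard reagents to chromones, N-acyl-4-pyridones and 4-methoxypyridinium salts, the Cu-catalysed enantioselective alkynylation of 4-silyloxybenzopyrylium triflates, and the racemic addition of Grignard reagents to 4-silyloxypyrylium triflates. No ring is closed: the step forms the exocyclic C2–C1′ bond on the intact O1–C6 ring and dearomatises it. The single stereocentre C2 is set by catalyst control alone, through ligand-directed delivery of the copper-bound alkyl group to the Re face of the attacked carbon of the planar pyrylium ion; the ligand antipode that gives this face is fixed in a pilot run, both being commercial. The step needs regioselectivity for C–H over C–CH3 and over C4, which the methyl group (the alternative would be a quaternary centre) and the 4-silyloxy donor should secure. It also needs the copper-bound path to outrun the racemic background addition, which slow addition of 5 at −78 °C favours, and 8 is protonated cold so that 6π ring opening of the 2H-pyran cannot scramble C2. The isolated (Z)-alkene at C14′ is not activated and should stay untouched.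

**Compound list**

1 | (Z)-1-bromooctadec-9-ene (oleyl bromide) | CCCCCCCC/C=C\CCCCCCCCBr | starting material
2 | 1,5-dibromopentane | BrCCCCCBr | starting material
3 | (Z)-octadec-9-enylmagnesium bromide | CCCCCCCC/C=C\CCCCCCCC[Mg]Br | intermediate
4 | (Z)-1-bromotricos-14-ene | CCCCCCCC/C=C\CCCCCCCCCCCCCBr | intermediate
5 | (Z)-tricos-14-enylmagnesium bromide | CCCCCCCC/C=C\CCCCCCCCCCCCC[Mg]Br | intermediate
6 | 2-methyl-4H-pyran-4-one | CC1=CC(=O)C=CO1 | starting material
7 | 2-methyl-4-(trimethylsilyloxy)pyrylium trifluoromethanesulfonate | C[Si](C)(C)OC1=CC(C)=[O+]C=C1.[O-]S(=O)(=O)C(F)(F)F | intermediate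
8 | (2R)-6-methyl-2-[(14Z)-tricos-14-en-1-yl]-4-(trimethylsilyloxy)-2H-pyran | CCCCCCCC/C=C\CCCCCCCCCCCCC[C@@H]1C=C(O[Si](C)(C)C)C=C(C)O1 | intermediate
9 | (2R)-6-methyl-2-[(14Z)-tricos-14-en-1-yl]-2,3-dihydro-4H-pyran-4-one | CCCCCCCC/C=C\CCCCCCCCCCCCC[C@@H]1CC(=O)C=C(C)O1 | target

**Step count and risks**

Total step count: 3. Longest linear sequence: 3 steps (1 → 4 → 5 → 9).

Steps most likely to fail:

Step 3 (Proposed new method). The uncatalysed addition of 5 to the pyrylium ion may compete with the copper-bound pathway and erode the enantiomeric purity. The Grignard reagent may also deprotonate the 2-methyl group of 7 and return 6, or add at C4 or at the methyl-bearing α-carbon. On warming, the 2H-pyran 8 may open by 6π electrocyclic ring opening to an acyclic dienone, which destroys C2. The fallback uses known chemistry and runs from 5 to 9. Compound 5 is formylated with DMF (Et2O, 0 °C; aq. HCl) to (Z)-tetracos-15-enal F1. Commercial (E)-4-methoxypent-3-en-2-one is converted (LDA, TMSCl, THF, −78 °C) into (3E)-4-methoxy-2-(trimethylsilyloxy)penta-1,3-diene F2. A Ti(OiPr)4/BINOL-catalysed enantioselective Mukaiyama aldol addition of F2 to F1 (BINOL antipode chosen for the 6R carbinol; 4 Å MS, Et2O, −20 °C; aqueous work-up) should give (6R,2E,20Z)-6-hydroxy-2-methoxynonacosa-2,20-dien-4-one F3. TFA in CH2Cl2 at 0 °C then closes the ring by 6-endo oxa-Michael addition and loss of methanol, which does not touch the carbinol centre, and the route is rejoined at 9.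

Step 1. A second substitution of 4 by 3, homo-coupling of 3 and a difficult separation of the non-polar products may lower the supply of 4. The fallback runs from 3 to 4. Compound 3 is coupled (Li2CuCl4, THF, −10 °C) with 1-bromo-5-chloropentane, whose C–Br bond alone should react, to give (Z)-1-chlorotricos-14-ene F4 without statistical control. Chloride–bromide exchange (excess bromoethane, NaBr cat., NMP, 65 °C, chloroethane distils off) then gives 4.

Step 2. Wurtz-type homo-coupling during slow magnesium insertion and precipitation of the long-chain reagent may give a weak or impure solution of 5. The fallback runs from 4 to 5. Finkelstein exchange (NaI, acetone, reflux) gives (Z)-1-iodotricos-14-ene F5. Iodine–lithium exchange (t-BuLi, 2.1 equiv, Et2O/pentane, −78 °C) gives (Z)-tricos-14-enyllithium F6, which MgBr2·OEt2 transmetalates to 5.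

**Further compounds**

F1 | step 3 | (Z)-tetracos-15-enal | CCCCCCCC/C=C\CCCCCCCCCCCCCC=O
F2 | step 3 | (3E)-4-methoxy-2-(trimethylsilyloxy)penta-1,3-diene | C=C(O[Si](C)(C)C)/C=C(\C)OC
F3 | step 3 | (6R,2E,20Z)-6-hydroxy-2-methoxynonacosa-2,20-dien-4-one | CCCCCCCC/C=C\CCCCCCCCCCCCC[C@@H](O)CC(=O)/C=C(\C)OC
F4 | step 1 | (Z)-1-chlorotricos-14-ene | CCCCCCCC/C=C\CCCCCCCCCCCCCCl
F5 | step 2 | (Z)-1-iodotricos-14-ene | CCCCCCCC/C=C\CCCCCCCCCCCCCI
F6 | step 2 | (Z)-tricos-14-enyllithium | CCCCCCCC/C=C\CCCCCCCCCCCCC[Li]
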